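Temperature is what differs between these flasks, at one charge and one time.

all flasks: J 10 mM; X 1.50 equiv; time 20 min

|  | remark | temperature |
|---|---|---|
| west | at 30 °C until 15 min, from then on at 80 °C |  |
| south-west |  | 80 °C |
| south |  | 30 °C |
| north |  | 55 °C |

    J → D (k1 = 0.0027 s⁻¹, Ea1 = 114 kJ mol⁻¹)
    X + D → X.D (k2 = 0.11 M⁻¹ s⁻¹, Ea2 = 44.0 kJ mol⁻¹)
    J ⇌ G (K3 = 0.54, k3 = 0.0015 s⁻¹, Ea3 = 101 kJ mol⁻¹, ΔH3 = −19.0 kJ mol⁻¹)
    J + X.D → J.X.D (k4 = 0.082 M⁻¹ s⁻¹, Ea4 = 48.0 kJ mol⁻¹)
    (constants at 80 °C)

- percent here means J units held: one J.X.D counts as two
- all constants are for 80 °C and move with temperature by the activation energies and enthalpies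

1. which flask leads in share of X.D in all that became X.D or J.X.D ("all alike" within 1.5 percentage points) (west / south-west / south / north / all alike)
2. share of X.D in all that became X.D or J.X.D, west
3. share of X.D in all that became X.D or J.X.D, south-west
4. share of X.D in all that became X.D or J.X.D, south
5. share of X.D in all that became X.D or J.X.D, north

I treat J.X.D as a correction to X.D and compute the correction. While the fraction of J stays near one, D grows in line with time, X.D with its square and J.X.D with its cube. Step 4 is then pseudo-first-order in X.D, with k4 times the charge of J as its constant. Integrating, and counting J.X.D double, gives 2/3 of k4 times charge times time. At 30 °C, k4 is 0.00553 M⁻¹ s⁻¹, so south reaches 0.0443 at 20 min. This number, the J units in J.X.D per J unit in X.D, is the tail ratio. It gives south a share of 95.8%. The premise holds in south, since step 1 takes a fraction of about 0.00536 of J.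

Now I turn the question round. For south to lose the lead, another flask must carry a smaller ratio than south. West, hot for its last 5.00 min, gets 0.164 from the same formula. That figure is rough, because k1 times that stretch is 0.810, so the premise fails in west's hot stretch. In south-west, J lives about 6.17 min under step 1, shorter than the time. I put that life in place of time and get 0.202, a rough share of 83.2%. South stands lower than the nearer of these rough figures, by a factor of 3.70, and I expect the true factor to be smaller.

The forecast names south, with 92% for west, 87.5% for south-west, 95.8% for south and 85.5% for north. Its ground is that “the cold flask (little conversion, J.X.D only a trace) and the late-heated flask (short hot period) keep the highest share”. My south-west figure lies lower than its figure.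

The flask gives south in the lead, with 92.0% for west, 88.0% for south-west, 95.7% for south and 85.6% for north. South still holds 98.9% of its J at 20.0 min. Time is what would make the forecast wrong: at 200 min south falls to 67.1%, lower than west's 89.2%. The tail ratio scaled to that time is 0.443, a share of 69.3%.

The neighbour of north kept at 40 °C has k4 of 0.0102 M⁻¹ s⁻¹, so its tail ratio is 0.0813 and its share 92.5%. Computed, that flask gives 92.5%.

The constants used here were set for the occasion.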